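Its constants are those of an exercise; the result is computed.

Which flask ends with more target, the one at the lower temperature or the hotter one, and by how much?

    starting material + catalyst → catalyst + target (k1 = 410 M⁻¹ min⁻¹, Ea1 = 64.0 kJ mol⁻¹)
    target + catalyst ⇌ isomer of the product + catalyst, rate k2*[catalyst]*[target] forward; the back reaction follows from the equilibrium constant (K2 = 14, k2 = 100 M⁻¹ min⁻¹, Ea2 = 39.0 kJ mol⁻¹, ΔH2 = −17.0 kJ mol⁻¹)
    solid substrate ⇌ starting material, rate k3*(cs3 - [starting material]) while solid is left; crystals form when [starting material] > cs3 (cs3 = 0.78 M, k3 = 0.082 min⁻¹)
    (constants at 80 °C)
- spring: solid substrate 1.0 M; catalyst 1.0 mM; temperature 80 °C; time 20 min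
- autumn: solid substrate 1.0 M; catalyst 1.0 mM; temperature 100 °C; time 20 min
- solid, in amounts per volume of the solution: solid substrate
- at 80 °C the constants are as listed, elsewhere as the activation energies and enthalpies make them
- at the start none of the solid substrate is in solution
- what has only dissolved of solid substrate counts as not reacted
1. the best flask by amount of target, in percent of the solid substrate charged; "all alike" if 1.5 percentage points covers them all (spring / autumn / all alike)
2. amount of target at the end, in percent of the solid substrate charged, spring
3. amount of target at the end, in percent of the solid substrate charged, autumn

*Where does a molecule go?* It leaves the solid substrate as starting material, becomes target at the catalyst, and then reaches a fork: at each moment it stays target or turns into the isomer of the product. The catalyst returns unchanged in the scheme, so this loss is pseudo-first-order, with constant k·c(catalyst), where k is the rate constant of the second step.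

*How fast is the feed?* If c(starting material) is taken as near zero, dissolving runs at 0.0640 M min⁻¹, and the scheme gives it no activation energy. At that estimated rate the charge lasts about 15.6 min, somewhat shorter than the run. I treat the feed as steady over the whole time t.

*What, then, is the chance of a target molecule born at a random moment?* Averaging its exponential survival over all birth moments gives (1 − e^−x)/x, with x = k·c(catalyst)·t. In spring x is 2.00, which gives 43.2%. This is the keep fraction: the share of steadily fed target still target at the end. In autumn the second step runs 2.0 times faster, so x is 4.08 and the keep fraction is 24.1%.

*You ignored the back reaction. Is that safe?* The equilibrium share of target is 6.67% in spring and 8.88% in autumn, each smaller than that flask's keep fraction. I accept the error and commit to spring, ahead by 19 percentage points, more than the margin.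

The forecast also names spring, with 43.6% for spring and 22.2% for autumn, on the grounds that “its faster isomerisation and still product-favoured equilibrium drain the target”. Its spring figure lies above my 43.2%, and its autumn figure lies below my 24.1%.

The simulation gives spring, with 43.6% in spring and 22.2% in autumn, the forecast's values; the keep fractions stood at 43.2% and 24.1%. In the autumn flask at 20.0 min, the half-life of target by the forward rate of the second step alone is 3.4 min, short against the 20 min of the run, and, each step taken net, target is being made more slowly than it is used up, at 0.0224 times that rate.

Now take the autumn flask with 0.0025 M of catalyst. Here x grows with the catalyst to 10.2, and the keep fraction falls to 9.81%. The simulation gives 10.2% of target.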